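(All runs are calculated for an exercise, noise included.)

Which stands higher at the end of autumn and of dawn, tris adduct or its isomer, and how much tris adduct is there?

| setting | oak | birch | autumn | dawn |
|---|---|---|---|---|
| starting material | 0.10 M | 0.10 M | 0.10 M | 0.10 M |
| coupling partner | 0.95 equiv | 2 equiv | 2.40 equiv | 1.20 equiv |
| remark | run made earlier | run made earlier |  |  |
| time |  |  | 1.0 h | 1.0 h |

- oak (time / min: tris adduct / %): 3.00: 0; 8.00: 1; 15.0: 5; 25.0: 4; 30.0: 6; 40.0: 7
- birch (time / min: tris adduct / %): 8.00: 18; 15.0: 22; 20.0: 27; 30.0: 27; 40.0: 32

(standard deviation of a reading: 2 percentage points)

* which of the two there is more of at the end, autumn (tris adduct / isomer of the product)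
* which of the two there is more of at the end, dawn (tris adduct / isomer of the product)
* tris adduct at the end, in percent of the starting material charged, autumn
* tris adduct at the end, in percent of the starting material charged, dawn

- the analysis behind the earlier runs scatters by 2 percentage points, standard deviation

I turn the question round and ask what the isomer of the product needs in order to lead. Tris adduct and its isomer each hold 3 coupling partners, and the partner is the limiting reagent in both flasks, so together they stay under a ceiling of the equivalents over 3. What tris adduct leaves of that ceiling is the room for the isomer. The isomer can lead only if tris adduct stands below half of the ceiling: 40.0 % in autumn and 20.0 % in dawn, my tipping line.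

The last readings of oak and birch, taken at the same time, give tris adduct a power of 2.04 in the equivalents, so I reckon 46.4 % for autumn and 11.3 % for dawn, both carrying the scatter. Autumn stands above its line, so tris adduct leads there. Dawn stands below its line, so the ceiling leaves dawn's ranking open. I assume that the isomerisation is a reversible, partner-free step that reaches equilibrium within the hour; that gives both flasks one ratio of isomer to tris adduct, and so I rank dawn like autumn: tris adduct.

The forecast says tris adduct at 48 % for autumn and isomer of the product, with tris adduct at 14 %, for dawn, on the ground that “scarce partner leaves product to isomerise”. It parts from me on dawn's ranking.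

The flask gives tris adduct in autumn, 47.3 % against 17.3 % of isomer, and tris adduct in dawn, 11.8 % against 4.32 %.

    starting material + coupling partner → mono adduct + by-product (k = 1.42 L mol⁻¹ min⁻¹)
    coupling partner + mono adduct → double product + by-product (k = 0.787 L mol⁻¹ min⁻¹)
    coupling partner + double product → tris adduct + by-product (k = 2.68 L mol⁻¹ min⁻¹)
    tris adduct ⇌ isomer of the product (K = 0.366, k = 0.589 min⁻¹)

Autumn's tris adduct lies above its tipping line, but dawn's lies below, so the ceiling does not give dawn's ranking. The main reason for the gap in tris adduct between the two flasks is their difference in equivalents of coupling partner: autumn's 47.3 % becomes 11.8 % without it. Part of the reason is the way back from isomer to tris adduct: the dawn run without it holds 0.0117 % of tris adduct instead of 11.8 %, and the answer turns. In a flask like autumn but with 9.60 equiv, the starting material caps the ceiling and the tipping line is 50.0 %; that flask gives 73.2 % of tris adduct and 26.8 % of isomer.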